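Ring B carries its carboxyl carbon on C1 and the acyloxymethyl arm on the neighbouring C6, with the C2 oxygen on the other side of C1. Both bonds, C6–CH2 and C1–CO2H, are cut back to a 3-alkoxyaryne across C1 and C6. In one pot this aryne, released at −78 °C from a 2-iodoaryl triflate by iodine–magnesium exchange, should take up the ring-A aroyloxymethyl magnesium carbenoid at C6 and carbon dioxide at C1. The precursors are 2-iodo-3,5-bis(methoxymethoxy)-4-methylphenyl triflate, made from 2-methylresorcinol, and iodomethyl 2,4-bis(methoxymethoxy)-3,6-dimethylbenzoate, made from atraric acid. Mild acid then removes the four methoxymethyl groups.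

Key step: step 9

Remark on numbering: ring A is the 2,4-dihydroxy-3,6-dimethylbenzoyl ring; ring B is the benzoic acid ring with C1 bearing CO2H, C2 OH, C3 CH3, C4 OH, C5 H and C6 the CH2O arm. The target has no stereocentre.

Step 1
Reactants: 1 2-methylresorcinol
Product: 2 1,3-bis(methoxymethoxy)-2-methylbenzene
Conditions: NaH, MOMCl, DMF, 0 °C to rt
Reagents that add atoms: chloromethyl methyl ether, COCCl
Why: Williamson-type O-alkylation of both phenoxides with the chloromethyl ether should give the bis-acetal, as no other nucleophilic site is present.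

Step 2
Reactants: 2 1,3-bis(methoxymethoxy)-2-methylbenzene
Product: 4 3,5-bis(methoxymethoxy)-4-methylphenol, via pinacol arylboronate 3 (not isolated)
Conditions: [Ir(OMe)(cod)]2 (cat.), 4,4'-di-tert-butyl-2,2'-bipyridine, B2pin2, THF, 80 °C; then aq. NaOH, H2O2, 0 °C
Reagents that add atoms: hydrogen peroxide, OO; bis(pinacolato)diboron, CC1(C)OB(OC1(C)C)B1OC(C)(C)C(C)(C)O1 (boryl group of 3 only)
Why: Iridium-catalysed C–H borylation is sterically governed and should go to C5, the only ring C–H without an ortho substituent, and alkaline peroxide oxidation of the arylboronate then gives the phenol with the base-stable acetals untouched (one-pot borylation–oxidation).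

Step 3
Reactants: 4 3,5-bis(methoxymethoxy)-4-methylphenol
Product: 5 2-iodo-3,5-bis(methoxymethoxy)-4-methylphenol
Conditions: NIS (1.0 equiv), MeCN, −20 to 0 °C, dark
Reagents that add atoms: N-iodosuccinimide, O=C1CCC(=O)N1I
Why: Electrophilic aromatic iodination ortho to the free phenol; the two open ring positions are equivalent by symmetry, so one equivalent of reagent at low temperature should stop at the mono-iodide.

Step 4
Reactants: 5 2-iodo-3,5-bis(methoxymethoxy)-4-methylphenol
Product: 6 2-iodo-3,5-bis(methoxymethoxy)-4-methylphenyl trifluoromethanesulfonate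
Conditions: PhNTf2, Et3N, DMAP (cat.), CH2Cl2, rt
Reagents that add atoms: N-phenylbis(trifluoromethanesulfonimide), O=S(=O)(N(c1ccccc1)S(=O)(=O)C(F)(F)F)C(F)(F)F
Why: O-Sulfonylation of the phenol with a mild triflyl donor under amine base spares the acetals; a triflate is chosen because its ortho-magnesiated form loses the sulfonate already at −78 °C.

Step 5
Reactants: 7 methyl 2,4-dihydroxy-3,6-dimethylbenzoate (atraric acid)
Product: 8 methyl 2,4-bis(methoxymethoxy)-3,6-dimethylbenzoate
Conditions: NaH, MOMCl, DMF, 0 °C to rt
Reagents that add atoms: chloromethyl methyl ether, COCCl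
Why: Williamson-type O-alkylation; full deprotonation with sodium hydride is used because the C2 hydroxyl is hydrogen-bonded to the ester and flanked by two substituents.

Step 6
Reactants: 8 methyl 2,4-bis(methoxymethoxy)-3,6-dimethylbenzoate
Product: 9 2,4-bis(methoxymethoxy)-3,6-dimethylbenzoic acid
Conditions: KOH, DMSO–H2O, 80 °C; then cold 1 M HCl to pH 4
Reagents that add atoms: potassium hydroxide, [K+].[OH-] (its oxygen ends in the carboxyl group)
Why: Saponification of the di-ortho-substituted methyl ester needs hot hydroxide in a dipolar solvent, which the base-stable acetals tolerate, and the acidification is kept cold and brief.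

Step 7
Reactants: 9 2,4-bis(methoxymethoxy)-3,6-dimethylbenzoic acid; 10 chloromethyl chlorosulfate
Product: 11 chloromethyl 2,4-bis(methoxymethoxy)-3,6-dimethylbenzoate
Conditions: NaHCO3, Bu4NHSO4 (cat.), CH2Cl2/H2O, 0 °C to rt
Reagents that add atoms: none
Why: Phase-transfer O-alkylation of the carboxylate, in which chlorosulfate is displaced in preference to chloride; the reaction takes place at the reagent carbon, so the hindered carbonyl is no obstacle.

Step 8
Reactants: 11 chloromethyl 2,4-bis(methoxymethoxy)-3,6-dimethylbenzoate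
Product: 12 iodomethyl 2,4-bis(methoxymethoxy)-3,6-dimethylbenzoate
Conditions: NaI, acetone, rt, dark
Reagents that add atoms: sodium iodide, [Na+].[I-]
Why: Finkelstein halide exchange on the activated chloromethyl ester, driven by precipitation of NaCl from acetone; the iodide is used without storage.

Step 9
Reactants: 12 iodomethyl 2,4-bis(methoxymethoxy)-3,6-dimethylbenzoate; 6 2-iodo-3,5-bis(methoxymethoxy)-4-methylphenyl trifluoromethanesulfonate; 13 carbon dioxide
Product: 18 6-{[2,4-bis(methoxymethoxy)-3,6-dimethylbenzoyl]oxymethyl}-2,4-bis(methoxymethoxy)-3-methylbenzoic acid, via aroyloxymethylmagnesium chloride 14 (not isolated), via magnesiated aryl triflate 15 (not isolated), via aryne 16 (not isolated), via arylmagnesium chloride 17 (not isolated)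
Conditions: 12 (1.5 equiv), iPrMgCl·LiCl, THF, −78 °C; then 6, Me3SiCH2MgCl, −78 °C; CO2 gas, −78 to 0 °C; cold 0.5 M HCl to pH 3
Reagents that add atoms: isopropylmagnesium chloride, CC(C)[Mg]Cl (MgCl of 14 and 17 only); (trimethylsilyl)methylmagnesium chloride, C[Si](C)(C)C[Mg]Cl (MgCl of 15 only)
Why: Proposed new method: iodine–magnesium exchange on 12 should give the chelate-stabilised aroyloxymethylmagnesium chloride 14, exchange on 6 by the poorly nucleophilic Me3SiCH2MgCl should give 15, which sheds magnesium chloride triflate at −78 °C to leave aryne 16, and 14 then adds its carbon to C6 (carbomagnesiation) so that the C1 arylmagnesium 17 can be carboxylated by CO2. The closest known reaction types are the addition of magnesium nucleophiles to arynes set free from 2-magnesiated aryl sulfonates with electrophilic capture of the new arylmagnesium, and the formation of α-magnesiated pivalates or hindered benzoates by exchange at −78 °C and their addition to carbon electrophiles; their union on an aryne has not been shown. No ring is closed and no stereocentre arises. Attack must occur at C6 and not at C1: the inductively withdrawing C2 methoxymethoxy group polarises the aryne so that negative charge builds at C1 beside oxygen, and C6 has the open C5–H flank. Carboxylation must also outrun 1,4-acyl transfer from the benzylic ester to C1, which the di-ortho-substituted aroyl group and the low temperature should hold back. Both partners are kept on magnesium because a zinc or copper reagent would take the aryl group from 15 and the arylzinc so formed would not eliminate, and a triflate is used so that the aryne is born at a temperature at which 14 persists.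

Step 10
Reactants: 18 6-{[2,4-bis(methoxymethoxy)-3,6-dimethylbenzoyl]oxymethyl}-2,4-bis(methoxymethoxy)-3-methylbenzoic acid
Product: 19 6-{[(2,4-dihydroxy-3,6-dimethylbenzoyl)oxy]methyl}-2,4-dihydroxy-3-methylbenzoic acid (CNP0110620.0)
Conditions: HCl (1.25 M in MeOH), THF, 0 °C to rt
Reagents that add atoms: none
Why: Acid-catalysed acetal solvolysis of the four aryl methoxymethyl ethers, with methanol trapping the methoxymethyl cation as dimethoxymethane; the di-ortho-substituted ester and acid should resist methanolysis and Fischer esterification at this temperature.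

Compound list
1 | 2-methylresorcinol | Cc1c(O)cccc1O | starting material
2 | 1,3-bis(methoxymethoxy)-2-methylbenzene | Cc1c(OCOC)cccc1OCOC | intermediate
3 | 2-[3,5-bis(methoxymethoxy)-4-methylphenyl]-4,4,5,5-tetramethyl-1,3,2-dioxaborolane | Cc1c(OCOC)cc(B2OC(C)(C)C(C)(C)O2)cc1OCOC | intermediate (not isolated)
4 | 3,5-bis(methoxymethoxy)-4-methylphenol | Cc1c(OCOC)cc(O)cc1OCOC | intermediate
5 | 2-iodo-3,5-bis(methoxymethoxy)-4-methylphenol | Cc1c(OCOC)cc(O)c(I)c1OCOC | intermediate
6 | 2-iodo-3,5-bis(methoxymethoxy)-4-methylphenyl trifluoromethanesulfonate | Cc1c(OCOC)cc(OS(=O)(=O)C(F)(F)F)c(I)c1OCOC | intermediate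
7 | methyl 2,4-dihydroxy-3,6-dimethylbenzoate (atraric acid) | COC(=O)c1c(C)cc(O)c(C)c1O | starting material
8 | methyl 2,4-bis(methoxymethoxy)-3,6-dimethylbenzoate | COC(=O)c1c(C)cc(OCOC)c(C)c1OCOC | intermediate
9 | 2,4-bis(methoxymethoxy)-3,6-dimethylbenzoic acid | Cc1cc(OCOC)c(C)c(OCOC)c1C(=O)O | intermediate
10 | chloromethyl chlorosulfate | ClCOS(Cl)(=O)=O | starting material
11 | chloromethyl 2,4-bis(methoxymethoxy)-3,6-dimethylbenzoate | Cc1cc(OCOC)c(C)c(OCOC)c1C(=O)OCCl | intermediate
12 | iodomethyl 2,4-bis(methoxymethoxy)-3,6-dimethylbenzoate | Cc1cc(OCOC)c(C)c(OCOC)c1C(=O)OCI | intermediate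
13 | carbon dioxide | O=C=O | starting material
14 | {[2,4-bis(methoxymethoxy)-3,6-dimethylbenzoyl]oxy}methylmagnesium chloride | Cc1cc(OCOC)c(C)c(OCOC)c1C(=O)OC[Mg]Cl | intermediate (not isolated)
15 | [2,4-bis(methoxymethoxy)-3-methyl-6-(trifluoromethanesulfonyloxy)phenyl]magnesium chloride | Cc1c(OCOC)cc(OS(=O)(=O)C(F)(F)F)c([Mg]Cl)c1OCOC | intermediate (not isolated)
16 | 3,5-bis(methoxymethoxy)-4-methylbenzyne (1,2-didehydrobenzene numbering) | COCOC1=C(C)C(OCOC)=CC#C1 | intermediate (not isolated)
17 | [6-({[2,4-bis(methoxymethoxy)-3,6-dimethylbenzoyl]oxy}methyl)-2,4-bis(methoxymethoxy)-3-methylphenyl]magnesium chloride | Cc1cc(OCOC)c(C)c(OCOC)c1C(=O)OCc1cc(OCOC)c(C)c(OCOC)c1[Mg]Cl | intermediate (not isolated)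
18 | 6-{[2,4-bis(methoxymethoxy)-3,6-dimethylbenzoyl]oxymethyl}-2,4-bis(methoxymethoxy)-3-methylbenzoic acid | Cc1cc(OCOC)c(C)c(OCOC)c1C(=O)OCc1cc(OCOC)c(C)c(OCOC)c1C(=O)O | intermediate
19 | 6-{[(2,4-dihydroxy-3,6-dimethylbenzoyl)oxy]methyl}-2,4-dihydroxy-3-methylbenzoic acid | Cc1cc(O)c(C)c(O)c1C(=O)OCc1cc(O)c(C)c(O)c1C(=O)O | target

Total step count: 10. Longest linear sequence: 6 steps (steps 1, 2, 3, 4, 9, 10, or equally steps 5, 6, 7, 8, 9, 10).

Steps most likely to fail

1. Step 9 (proposed new method). The carbenoid may decompose by loss of magnesium aroate or add too slowly, so that the aryne is consumed by the exchange reagent or by oligomerisation; acyl migration to C1 may also precede carboxylation. The fallback uses known chemistry, sets out from boronate 3 (isolated before the oxidation of step 2) together with acid 9, and comes back at 17 and hence 18. Matteson homologation of 3 with chloromethyllithium (ICH2Cl, n-BuLi, THF, −78 °C to rt) should give 2-[3,5-bis(methoxymethoxy)-4-methylbenzyl]-4,4,5,5-tetramethyl-1,3,2-dioxaborolane F1, which alkaline H2O2 should oxidise to [3,5-bis(methoxymethoxy)-4-methylphenyl]methanol F2. NIS in MeCN should iodinate one of the two equivalent positions ortho to the hydroxymethyl group to give [2-iodo-3,5-bis(methoxymethoxy)-4-methylphenyl]methanol F3. A Mitsunobu esterification with 9 (PPh3, DIAD, THF) should give [2-iodo-3,5-bis(methoxymethoxy)-4-methylphenyl]methyl 2,4-bis(methoxymethoxy)-3,6-dimethylbenzoate F4. Iodine–magnesium exchange (iPrMgCl·LiCl, THF, −40 °C) should then form 17 without any aryne, and CO2 gives 18, where step 10 follows. This replaces steps 3, 4, 7 and 8 by five operations.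

2. Step 10. During acetal cleavage the C1 carboxyl group may attack the benzylic carbon and expel the ring-A acid (lactonisation to a phthalide), or the freed 2,4-dihydroxybenzoic acid may lose CO2. The fallback sets out from 18 and comes back at 19 with the carboxyl group masked while acid is present. Alkylation of 18 (allyl bromide, KHCO3, DMF, rt) should give prop-2-en-1-yl 6-{[2,4-bis(methoxymethoxy)-3,6-dimethylbenzoyl]oxymethyl}-2,4-bis(methoxymethoxy)-3-methylbenzoate F5. HCl in MeOH/THF should then give prop-2-en-1-yl 6-{[(2,4-dihydroxy-3,6-dimethylbenzoyl)oxy]methyl}-2,4-dihydroxy-3-methylbenzoate F6. Neutral deallylation with Pd(PPh3)4 (zerovalent palladium) and morpholine in THF at rt (Tsuji–Trost type) should release 19.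

3. Step 3. The very electron-rich phenol may be iodinated a second time at the other equivalent position, and traces of acid may remove an acetal. The fallback sets out from 4 and comes back at 6 with the order of the two operations reversed. Sulfonylation of 4 (PhNTf2, Et3N, CH2Cl2) should give 3,5-bis(methoxymethoxy)-4-methylphenyl trifluoromethanesulfonate F7. Its less activated ring should stop at mono-iodination with I2 and AgO2CCF3 (NaHCO3, CHCl3, 0 °C), giving 6 directly.

Further compounds
F1 | step 9 | 2-[3,5-bis(methoxymethoxy)-4-methylbenzyl]-4,4,5,5-tetramethyl-1,3,2-dioxaborolane | Cc1c(OCOC)cc(CB2OC(C)(C)C(C)(C)O2)cc1OCOC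
F2 | step 9 | [3,5-bis(methoxymethoxy)-4-methylphenyl]methanol | Cc1c(OCOC)cc(CO)cc1OCOC
F3 | step 9 | [2-iodo-3,5-bis(methoxymethoxy)-4-methylphenyl]methanol | Cc1c(OCOC)cc(CO)c(I)c1OCOC
F4 | step 9 | [2-iodo-3,5-bis(methoxymethoxy)-4-methylphenyl]methyl 2,4-bis(methoxymethoxy)-3,6-dimethylbenzoate | Cc1cc(OCOC)c(C)c(OCOC)c1C(=O)OCc1cc(OCOC)c(C)c(OCOC)c1I
F5 | step 10 | prop-2-en-1-yl 6-{[2,4-bis(methoxymethoxy)-3,6-dimethylbenzoyl]oxymethyl}-2,4-bis(methoxymethoxy)-3-methylbenzoate | Cc1cc(OCOC)c(C)c(OCOC)c1C(=O)OCc1cc(OCOC)c(C)c(OCOC)c1C(=O)OCC=C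
F6 | step 10 | prop-2-en-1-yl 6-{[(2,4-dihydroxy-3,6-dimethylbenzoyl)oxy]methyl}-2,4-dihydroxy-3-methylbenzoate | Cc1cc(O)c(C)c(O)c1C(=O)OCc1cc(O)c(C)c(O)c1C(=O)OCC=C
F7 | step 3 | 3,5-bis(methoxymethoxy)-4-methylphenyl trifluoromethanesulfonate | Cc1c(OCOC)cc(OS(=O)(=O)C(F)(F)F)cc1OCOC
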